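Early in larch, at 0.500 d, rings already read 4.4% and no later reading lay above that, while links fell from 16.3% to 6.3%, so I counted rings as made during coupling.

| setting | elm | maple | ash | larch | Friday's | Wednesday's | Monday's | Sunday's |
|---|---|---|---|---|---|---|---|---|
| first end groups | 42 mM | 42 mM | 42 mM | 42 mM | 42 mM | 42 mM (fed, over 50 h) | 42 mM | 42 mM |
| second end groups | 42 mM | 42 mM | 42 mM | 21 mM | 42.0 mM | 42.0 mM | 42.0 mM (fed, over 50 h) | 42.0 mM |
| protic impurity | 8.4 mM | 4.2 mM | 6.3 mM | 8.4 mM | 8.40 mM | 8.40 mM | 8.40 mM | 8.40 mM |
| temperature | 20 °C | 35 °C | 20 °C | 35 °C | 35 °C | 35 °C |  |  |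
| remark | run made earlier | run made earlier | run made earlier | run made earlier | everything together at the start | all else is in the flask from the start; the feed brings no volume worth counting | the addition at 15 °C, then warmed to 35 °C; the feed brings no volume worth counting | everything together at the start at 15 °C, warmed to 35 °C at 50 h |
| time |  |  |  |  | 5.0 d | 5.0 d | 5.0 d | 5.0 d |

| run | time / d | rings / % | links / % |
|---|---|---|---|
| elm | 2.00 | 2.4 | 54.9 |
| elm | 4.00 | 1.9 | 40.7 |
| elm | 6.00 | 3.4 | 31.7 |
| elm | 8.00 | 3.1 | 21.9 |
| elm | 10.0 | 2.6 | 18.7 |
| maple | 0.500 | 6.0 | 46.8 |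
| maple | 1.67 | 6.3 | 20.4 |
| maple | 3.00 | 4.0 | 19.3 |
| maple | 4.00 | 5.0 | 18.0 |
| maple | 6.00 | 4.5 | 19.6 |
| ash | 2.50 | 2.5 | 55.3 |
| ash | 5.00 | 2.3 | 37.0 |
| ash | 8.00 | 1.3 | 23.6 |
| ash | 10.0 | 2.0 | 19.9 |
| ash | 12.0 | 2.4 | 15.1 |
| larch | 0.500 | 4.4 | 16.3 |
| larch | 0.833 | 3.8 | 11.8 |
| larch | 1.67 | 3.6 | 8.2 |
| larch | 3.00 | 3.9 | 7.1 |
| larch | 6.00 | 3.3 | 6.3 |

(readings scatter by 1 percentage point)

- the earlier runs were read with a standard deviation of 1 percentage point
- steps that have been proposed: first end groups + second end groups -> links; first end groups + second end groups -> rings; links <-> isomer of the product; second end groups + protic impurity -> quenched reagent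

1. the flask with the highest amount of rings, in percent of the first end groups charged ("all alike" if they lie within 1.5 percentage points) (Friday's / Wednesday's / Monday's / Sunday's / all alike)
2. final rings, as a percentage of the first end groups charged, in Friday's
3. final rings, as a percentage of the first end groups charged, in Wednesday's
4. final rings, as a percentage of the first end groups charged, in Monday's
5. final rings, as a percentage of the first end groups charged, in Sunday's

To whoever takes over the bench: second end groups are the limiting reagent, and I took their usable amount U as charge minus protic impurity. I assumed that ring closure ignores c(second end groups) while link formation scales with it, so rings per link equal s/c(second end groups) and rings come to s·ln(1+U/s). Larch, with U of 12.6 mM and mean rings of 1.60 mM, gave s = 0.498 mM at 35 °C: the crossing concentration, the c(second end groups) at which ring closure and link formation run equally fast. On maple this s gives 2.16 mM, and its mean reading was 2.17 mM. Elm and ash, pooled, read s = 0.216 mM at 20 °C, and the same logarithmic slope gave 0.163 mM at 15 °C.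

With U of 33.6 mM, expect 5.01% rings in Friday's, the same in Wednesday's, where c(second end groups) sweeps the same range, and 2.07% in Sunday's. Monday's I could not size, but its feed holds c(second end groups) low, so I put it highest. Do not warm Monday's before the feed ends: its card holds the addition at 15 °C, where my s is 0.163 mM, against 0.498 mM at 35 °C.

The forecast said Monday's with 9%, against 5% for Friday's, 5% for Wednesday's and 2% for Sunday's: “second end groups starved, which favours rings despite the cold”.

Monday's gave 10.3%, more than Friday's 5.19%, Wednesday's 5.37% and Sunday's 2.06%.

    first end groups + second end groups → links (k = 54.5 /M/h, Ea = 51.0 kJ/mol)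
    first end groups + second end groups → rings, rate k2*[first end groups] as long as [second end groups] is above zero (k = 0.0298 /h, Ea = 94.0 kJ/mol)
    links ⇌ isomer of the product (K = 3.60, k = 0.0590 /h, Ea = 105 kJ/mol, ΔH = −42.0 kJ/mol)
    second end groups + protic impurity → quenched reagent (k = 197 /M/h, Ea = 54.0 kJ/mol)
    (constants at 35 °C)

Over its first 50 h, Monday's held a mean c(second end groups) of 1.67 mM, about ten times my s for 15 °C. In the neighbour of Sunday's charged with 110 mM of first end groups, where quenched reagent reached 6.07 mM, s·ln(1+U/s) with U left at 33.6 mM gives 0.790% of that charge, and that flask stood at 0.769%.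

The numbers in the tables come from a simulation for an exercise; scatter was added.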